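The target is a cis,cis-3,3''-biflavanone, (2R,3R,2''R,3''R). All four stereocentres (C2, C3, C3'', C2'') are set first in a twofold-symmetric bis-γ-lactone, made by auxiliary-controlled oxidative enolate dimerisation and double benzylic lactonisation. Two different 2-fluoroaryllithiums then open the lactones to aryl ketones and free the C2 and C2'' hydroxyls. The key step exploits that O1 on C2 lies β to the C4 ketone while C8a of ring A is ortho to it: a double intramolecular SNAr of the benzylic alkoxides on the carbonyl-activated C8a–F carbons closes pyranone ring C (O1–C8a) and its counterpart ring F (O1''–C8a'') in one operation, carrying the epimerisable cis-2,3 arrays through untouched.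

Key step: step 10

Numbering: flavanone numbering is used. Unprimed atoms and rings A (benzo) and C (pyranone) belong to the 5,7-dihydroxy half; double-primed atoms and rings D (benzo) and F (pyranone) belong to the 7-methoxy half.

Assumption: the γ-hydroxy ketones 12 and 17 are drawn as open-chain tautomers. They should equilibrate with the cyclic lactols (hemiketals), which reopen under the basic conditions of the following step.

Step 1
Reactants: 1 (R)-4-benzyloxazolidin-2-one; 2 3-(4-methoxyphenyl)propanoyl chloride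
Product: 3 (R)-4-benzyl-3-[3-(4-methoxyphenyl)propanoyl]oxazolidin-2-one
Conditions: Et3N, DMAP (cat.), CH2Cl2, 0 °C to rt
Reagents that add atoms: none
Why: DMAP-catalysed N-acylation of the oxazolidinone by the acid chloride should give the imide cleanly, and no stereocentre is formed.

Step 2
Reactants: 3 (R)-4-benzyl-3-[3-(4-methoxyphenyl)propanoyl]oxazolidin-2-one (two molecules are joined)
Product: 5 (4R,4'R)-3,3'-[(2S,3S)-2,3-bis(4-methoxybenzyl)butanedioyl]bis(4-benzyloxazolidin-2-one), via lithium Z-enolate 4 (not isolated)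
Conditions: LiN(i-Pr)2 (1.1 equiv), THF, −78 °C; then TiCl4 (1.1 equiv), −78 °C to rt
Reagents that add atoms: a second molecule of 3, COc1ccc(CCC(=O)N2[C@H](Cc3ccccc3)COC2=O)cc1
Why: Oxidative enolate homocoupling, in which TiCl4 (tetravalent titanium) oxidises the chelated Z-enolate by one electron and two α-carbonyl radicals, one from each molecule of 3, should dimerise on the face opposite the benzyl group of each (R)-auxiliary, which sets both new centres S (C3 and C3'' of the target).

Step 3
Reactants: 5 (4R,4'R)-3,3'-[(2S,3S)-2,3-bis(4-methoxybenzyl)butanedioyl]bis(4-benzyloxazolidin-2-one)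
Product: 6 (2S,3S)-2,3-bis(4-methoxybenzyl)butanedioic acid
Conditions: LiOH, H2O2, THF/H2O, 0 °C; then Na2SO3; then HCl to pH 2
Reagents that add atoms: hydrogen peroxide, OO (as lithium hydroperoxide; one oxygen of each CO2H)
Why: Hydroperoxide-mediated cleavage of the N-acyl oxazolidinones attacks the exocyclic carbonyls selectively and should release the diacid without epimerising the α-centres, the auxiliary being recovered.

Step 4
Reactants: 6 (2S,3S)-2,3-bis(4-methoxybenzyl)butanedioic acid
Product: 8 (3R,3aR,6R,6aR)-3,6-bis(4-methoxyphenyl)tetrahydrofuro[3,4-c]furan-1,4-dione, via monolactone acid 7 (not isolated)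
Conditions: DDQ (2.4 equiv), 1,4-dioxane, 80 °C
Reagents that add atoms: none
Why: Dehydrogenative benzylic lactonisation, in which DDQ abstracts hydride from each 4-methoxybenzylic CH2 and the anisyl-stabilised cation is trapped 5-exo by the carboxyl on the distal α-carbon; the aryl group should end trans to the neighbouring carboxyl and, in the second closure, on the convex face of the cis-fused bicycle (substrate control, reinforced by reversible ionisation of the anisylic C–O bond), which sets C2 and C2'' as R.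

Step 5
Reactants: 9 4-bromo-3,5-difluoroanisole
Product: 10 1-(benzyloxy)-2-bromo-3-fluoro-5-methoxybenzene
Conditions: BnOH (1.05 equiv), NaH, DMF, 0 to 70 °C
Reagents that add atoms: benzyl alcohol, OCc1ccccc1
Why: SNAr of sodium benzyloxide on one of the two equivalent fluorides (activated by the ortho bromine and the meta fluorine) should stop after one substitution because the new alkoxy group is a weaker activator than the fluorine it replaces, which fixes the substitution pattern of ring D without any regiochemical choice.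

Step 6
Reactants: 10 1-(benzyloxy)-2-bromo-3-fluoro-5-methoxybenzene; 8 (3R,3aR,6R,6aR)-3,6-bis(4-methoxyphenyl)tetrahydrofuro[3,4-c]furan-1,4-dione (1.5 equiv)
Product: 12 (3R,4R,5R)-4-[2-(benzyloxy)-6-fluoro-4-methoxybenzoyl]-3-[(R)-hydroxy(4-methoxyphenyl)methyl]-5-(4-methoxyphenyl)dihydrofuran-2(3H)-one, via aryllithium 11 (not isolated)
Conditions: 10, n-BuLi, THF, −78 °C; cannulated into 8, THF, −78 °C; AcOH, −78 °C
Reagents that add atoms: none
Why: Bromine–lithium exchange followed by 1,2-addition of the aryllithium to one of the two homotopic lactone carbonyls gives a lithium lactolate that is stable at −78 °C; an excess of 8 should favour mono-addition (unreacted 8 is recovered) and no stereocentre is touched.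

Step 7
Reactants: 13 4-bromo-3,5-difluorophenol
Product: 14 5-(benzyloxy)-2-bromo-1,3-difluorobenzene
Conditions: BnBr, K2CO3, DMF, rt
Reagents that add atoms: benzyl bromide, BrCc1ccccc1
Why: Williamson etherification of the acidic fluorophenol should proceed cleanly.

Step 8
Reactants: 14 5-(benzyloxy)-2-bromo-1,3-difluorobenzene
Product: 15 1,5-bis(benzyloxy)-2-bromo-3-fluorobenzene
Conditions: BnOH (1.05 equiv), NaH, DMF, 0 to 70 °C
Reagents that add atoms: benzyl alcohol, OCc1ccccc1
Why: The same mono-selective SNAr as in step 5 replaces one of two equivalent fluorides and gives the ring A precursor as a single regioisomer.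

Step 9
Reactants: 15 1,5-bis(benzyloxy)-2-bromo-3-fluorobenzene (2.2 equiv); 12 (3R,4R,5R)-4-[2-(benzyloxy)-6-fluoro-4-methoxybenzoyl]-3-[(R)-hydroxy(4-methoxyphenyl)methyl]-5-(4-methoxyphenyl)dihydrofuran-2(3H)-one
Product: 17 (2R,3R)-1-[2,4-bis(benzyloxy)-6-fluorophenyl]-4-[2-(benzyloxy)-6-fluoro-4-methoxyphenyl]-2,3-bis[(R)-hydroxy(4-methoxyphenyl)methyl]butane-1,4-dione, via aryllithium 16 (not isolated)
Conditions: 15, n-BuLi, THF, −78 °C; then 12, THF, −78 °C; AcOH, −78 °C
Reagents that add atoms: none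
Why: The first equivalent of 16 deprotonates the hydroxyl of 12 to a lithium lactolate that masks the existing ketone, and the second adds to the remaining lactone carbonyl (aryllithium 1,2-addition stopping at the lactolate), so no stereocentre is touched.

Step 10
Reactants: 17 (2R,3R)-1-[2,4-bis(benzyloxy)-6-fluorophenyl]-4-[2-(benzyloxy)-6-fluoro-4-methoxyphenyl]-2,3-bis[(R)-hydroxy(4-methoxyphenyl)methyl]butane-1,4-dione
Product: 19 (2R,3R)-5,7-bis(benzyloxy)-3-[(2R,3R)-5-(benzyloxy)-7-methoxy-2-(4-methoxyphenyl)-4-oxochroman-3-yl]-2-(4-methoxyphenyl)chroman-4-one, via mono-cyclised fluoro ketone 18 (not isolated)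
Conditions: KN(SiMe3)2 (2.05 equiv), THF/DMF, −40 to 0 °C; then pH 7 buffer
Reagents that add atoms: none
Why: Two equivalents of base convert the lactol/hydroxy-ketone tautomers into potassium alkoxides, and ring–chain opening exposes each benzylic alkoxide O1 (O1'') β to its own aryl ketone; the alkoxide adds to the fluorine-bearing carbon C8a (C8a'') ortho to the C4 (C4'') carbonyl, the Meisenheimer complex is stabilised by that carbonyl, and fluoride leaves (addition–elimination SNAr). The closest known reaction type is the intramolecular SNAr etherification of 2-fluoroaryl ketones that gives chromones, chroman-4-ones and 4-quinolones. Ring C and ring F are each closed in a 6-endo-trig mode (the C4a=C8a bond that relays the charge to the C4 carbonyl lies inside the new ring, as in the oxa-Michael closure of a 2'-hydroxychalcone) by formation of the aryl ether bonds O1–C8a and O1''–C8a'' (either ring may close first; 18 is drawn with ring F closed). No stereocentre is formed: C2 and C2'' keep their configuration because their C–O bonds are never broken, and C3 and C3'' are retained as long as no enolisation occurs, so the two syn-aldol arrays become the two cis-2,3 rings. The step needs six- over seven-membered closure (attack on the distal fluoroarene) and closure faster than retro-aldol cleavage or C3 enolisation; the ortho-carbonyl geometry favours the six-membered Meisenheimer complex, and low temperature with just two equivalents of base, consumed as KF, leaves no base to epimerise the product.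

Step 11
Reactants: 19 (2R,3R)-5,7-bis(benzyloxy)-3-[(2R,3R)-5-(benzyloxy)-7-methoxy-2-(4-methoxyphenyl)-4-oxochroman-3-yl]-2-(4-methoxyphenyl)chroman-4-one
Product: 20 (2R,3R)-5,7-dihydroxy-3-[(2R,3R)-5-hydroxy-7-methoxy-2-(4-methoxyphenyl)-4-oxochroman-3-yl]-2-(4-methoxyphenyl)chroman-4-one
Conditions: H2 (1 atm), 10% Pd/C, EtOAc, rt
Reagents that add atoms: none
Why: Hydrogenolysis of the three aryl benzyl ethers over Pd/C under neutral conditions should leave the less reactive secondary C2–O1 and C2''–O1'' benzylic ethers, the ketones, the methyl ethers and all four stereocentres untouched.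

Compound list

1 | (R)-4-benzyloxazolidin-2-one | O=C1N[C@H](Cc2ccccc2)CO1 | starting material
2 | 3-(4-methoxyphenyl)propanoyl chloride | COc1ccc(CCC(=O)Cl)cc1 | starting material
3 | (R)-4-benzyl-3-[3-(4-methoxyphenyl)propanoyl]oxazolidin-2-one | COc1ccc(CCC(=O)N2[C@H](Cc3ccccc3)COC2=O)cc1 | intermediate
4 | lithium Z-enolate of 3 | COc1ccc(C/C=C(\O[Li])N2[C@H](Cc3ccccc3)COC2=O)cc1 | intermediate
5 | (4R,4'R)-3,3'-[(2S,3S)-2,3-bis(4-methoxybenzyl)butanedioyl]bis(4-benzyloxazolidin-2-one) | COc1ccc(C[C@H](C(=O)N2[C@H](Cc3ccccc3)COC2=O)[C@@H](C(=O)N2[C@H](Cc3ccccc3)COC2=O)Cc2ccc(OC)cc2)cc1 | intermediate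
6 | (2S,3S)-2,3-bis(4-methoxybenzyl)butanedioic acid | COc1ccc(C[C@H](C(=O)O)[C@@H](C(=O)O)Cc2ccc(OC)cc2)cc1 | intermediate
7 | (2R,3R,4S)-4-(4-methoxybenzyl)-2-(4-methoxyphenyl)-5-oxotetrahydrofuran-3-carboxylic acid | COc1ccc([C@@H]2OC(=O)[C@@H](Cc3ccc(OC)cc3)[C@H]2C(=O)O)cc1 | intermediate
8 | (3R,3aR,6R,6aR)-3,6-bis(4-methoxyphenyl)tetrahydrofuro[3,4-c]furan-1,4-dione (cis-fused, both aryl groups exo) | COc1ccc([C@@H]2OC(=O)[C@@H]3[C@H]2C(=O)O[C@H]3c2ccc(OC)cc2)cc1 | intermediate
9 | 4-bromo-3,5-difluoroanisole | COc1cc(F)c(Br)c(F)c1 | starting material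
10 | 1-(benzyloxy)-2-bromo-3-fluoro-5-methoxybenzene | COc1cc(F)c(Br)c(OCc2ccccc2)c1 | intermediate
11 | [2-(benzyloxy)-6-fluoro-4-methoxyphenyl]lithium | COc1cc(F)c([Li])c(OCc2ccccc2)c1 | intermediate
12 | (3R,4R,5R)-4-[2-(benzyloxy)-6-fluoro-4-methoxybenzoyl]-3-[(R)-hydroxy(4-methoxyphenyl)methyl]-5-(4-methoxyphenyl)dihydrofuran-2(3H)-one | COc1ccc([C@H](O)[C@@H]2C(=O)O[C@H]([C@@H]2C(=O)c2c(F)cc(OC)cc2OCc2ccccc2)c2ccc(OC)cc2)cc1 | intermediate
13 | 4-bromo-3,5-difluorophenol | Oc1cc(F)c(Br)c(F)c1 | starting material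
14 | 5-(benzyloxy)-2-bromo-1,3-difluorobenzene | Fc1cc(OCc2ccccc2)cc(F)c1Br | intermediate
15 | 1,5-bis(benzyloxy)-2-bromo-3-fluorobenzene | Fc1cc(OCc2ccccc2)cc(OCc2ccccc2)c1Br | intermediate
16 | [2,4-bis(benzyloxy)-6-fluorophenyl]lithium | Fc1cc(OCc2ccccc2)cc(OCc2ccccc2)c1[Li] | intermediate
17 | (2R,3R)-1-[2,4-bis(benzyloxy)-6-fluorophenyl]-4-[2-(benzyloxy)-6-fluoro-4-methoxyphenyl]-2,3-bis[(R)-hydroxy(4-methoxyphenyl)methyl]butane-1,4-dione | COc1ccc([C@H](O)[C@H](C(=O)c2c(F)cc(OCc3ccccc3)cc2OCc2ccccc2)[C@@H](C(=O)c2c(F)cc(OC)cc2OCc2ccccc2)[C@@H](O)c2ccc(OC)cc2)cc1 | intermediate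
18 | (2R,3R)-5-(benzyloxy)-3-[(2R,3R)-1-[2,4-bis(benzyloxy)-6-fluorophenyl]-3-hydroxy-3-(4-methoxyphenyl)-1-oxopropan-2-yl]-7-methoxy-2-(4-methoxyphenyl)chroman-4-one | COc1ccc([C@H](O)[C@H](C(=O)c2c(F)cc(OCc3ccccc3)cc2OCc2ccccc2)[C@H]2C(=O)c3c(OCc4ccccc4)cc(OC)cc3O[C@H]2c2ccc(OC)cc2)cc1 | intermediate
19 | (2R,3R)-5,7-bis(benzyloxy)-3-[(2R,3R)-5-(benzyloxy)-7-methoxy-2-(4-methoxyphenyl)-4-oxochroman-3-yl]-2-(4-methoxyphenyl)chroman-4-one | COc1ccc([C@@H]2Oc3cc(OCc4ccccc4)cc(OCc4ccccc4)c3C(=O)[C@@H]2[C@H]2C(=O)c3c(OCc4ccccc4)cc(OC)cc3O[C@H]2c2ccc(OC)cc2)cc1 | intermediate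
20 | (2R,3R)-5,7-dihydroxy-3-[(2R,3R)-5-hydroxy-7-methoxy-2-(4-methoxyphenyl)-4-oxochroman-3-yl]-2-(4-methoxyphenyl)chroman-4-one (CNP0184936.2) | COc1ccc([C@@H]2Oc3cc(O)cc(O)c3C(=O)[C@@H]2[C@H]2C(=O)c3c(O)cc(OC)cc3O[C@H]2c2ccc(OC)cc2)cc1 | target

Total step count: 11.
Longest linear sequence: 8 steps (steps 1, 2, 3, 4, 6, 9, 10, 11).

Steps most likely to fail

1. Step 10 (key step). The potassium aldolates may fragment by retro-aldol cleavage of the C2–C3 bond, or C3 may epimerise by enolisation, before the rings close; the lactol forms may also fail to open. Fallback: from 17, both carbinol oxygens are silylated (Me3SiCl, imidazole, DMF), which should trap the open-chain form as the bis(trimethylsilyl) ether of 17, (2R,3R)-1-[2,4-bis(benzyloxy)-6-fluorophenyl]-4-[2-(benzyloxy)-6-fluoro-4-methoxyphenyl]-2,3-bis[(R)-(4-methoxyphenyl)(trimethylsilyloxy)methyl]butane-1,4-dione F1. Catalytic anhydrous CsF in DMF at rt then triggers a desilylative SNAr, each ring closure releasing the fluoride that unmasks the next alkoxide, so no stoichiometric strong base is present. This comes back to the route at 19.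

2. Step 4. The benzylic cation may lose a proton to give an arylidene succinic acid instead of being trapped, or the second oxidation may stall at the monolactone. Fallback: from 6, esterification (MeOH, H2SO4 cat.) gives dimethyl (2S,3S)-2,3-bis(4-methoxybenzyl)butanedioate F2. Wohl–Ziegler bromination (N-bromosuccinimide, AIBN, PhCF3, 80 °C) gives dimethyl (2S,3S)-2,3-bis[bromo(4-methoxyphenyl)methyl]butanedioate F3 as a mixture of epimers at the CHBr carbons. On warming in MeCN (AgBF4 if needed) the anisylic bromides ionise, the distal ester carbonyl oxygen closes each lactone with loss of bromomethane, and the same exo (thermodynamic) control applies. This comes back to the route at 8.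

3. Step 6. Mono-selectivity may be lost by addition to both lactones, and the hindered, basic aryllithium may enolise the lactone instead of adding. Fallback: the differentiation is moved to the end. From 8, an excess of 16 gives the symmetric (2R,3R)-1,4-bis[2,4-bis(benzyloxy)-6-fluorophenyl]-2,3-bis[(R)-hydroxy(4-methoxyphenyl)methyl]butane-1,4-dione F4. The double SNAr of step 10 then gives (2R,2'R,3R,3'R)-5,5',7,7'-tetrakis(benzyloxy)-2,2'-bis(4-methoxyphenyl)-[3,3'-bichromane]-4,4'-dione F5, and hydrogenolysis (H2, Pd/C) gives (2R,2'R,3R,3'R)-5,5',7,7'-tetrahydroxy-2,2'-bis(4-methoxyphenyl)-[3,3'-bichromane]-4,4'-dione F6. One equivalent of trimethylsilyldiazomethane (MeOH/toluene, 0 °C) should methylate one of the two acidic, non-chelated 7-hydroxyls while the hydrogen-bonded 5-hydroxyls stay free; unreacted tetraphenol is recycled. This comes back to the route at 20 and no longer needs 9 to 12.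

Further compounds

F1 | step 10 | (2R,3R)-1-[2,4-bis(benzyloxy)-6-fluorophenyl]-4-[2-(benzyloxy)-6-fluoro-4-methoxyphenyl]-2,3-bis[(R)-(4-methoxyphenyl)(trimethylsilyloxy)methyl]butane-1,4-dione | COc1ccc([C@H](O[Si](C)(C)C)[C@H](C(=O)c2c(F)cc(OCc3ccccc3)cc2OCc2ccccc2)[C@@H](C(=O)c2c(F)cc(OC)cc2OCc2ccccc2)[C@@H](O[Si](C)(C)C)c2ccc(OC)cc2)cc1
F2 | step 4 | dimethyl (2S,3S)-2,3-bis(4-methoxybenzyl)butanedioate | COc1ccc(C[C@H](C(=O)OC)[C@@H](C(=O)OC)Cc2ccc(OC)cc2)cc1
F3 | step 4 | dimethyl (2S,3S)-2,3-bis[bromo(4-methoxyphenyl)methyl]butanedioate (mixture of epimers at the CHBr carbons) | COc1ccc(C(Br)[C@H](C(=O)OC)[C@@H](C(=O)OC)C(Br)c2ccc(OC)cc2)cc1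
F4 | step 6 | (2R,3R)-1,4-bis[2,4-bis(benzyloxy)-6-fluorophenyl]-2,3-bis[(R)-hydroxy(4-methoxyphenyl)methyl]butane-1,4-dione | COc1ccc([C@H](O)[C@H](C(=O)c2c(F)cc(OCc3ccccc3)cc2OCc2ccccc2)[C@@H](C(=O)c2c(F)cc(OCc3ccccc3)cc2OCc2ccccc2)[C@@H](O)c2ccc(OC)cc2)cc1
F5 | step 6 | (2R,2'R,3R,3'R)-5,5',7,7'-tetrakis(benzyloxy)-2,2'-bis(4-methoxyphenyl)-[3,3'-bichromane]-4,4'-dione | COc1ccc([C@@H]2Oc3cc(OCc4ccccc4)cc(OCc4ccccc4)c3C(=O)[C@@H]2[C@H]2C(=O)c3c(OCc4ccccc4)cc(OCc4ccccc4)cc3O[C@H]2c2ccc(OC)cc2)cc1
F6 | step 6 | (2R,2'R,3R,3'R)-5,5',7,7'-tetrahydroxy-2,2'-bis(4-methoxyphenyl)-[3,3'-bichromane]-4,4'-dione | COc1ccc([C@@H]2Oc3cc(O)cc(O)c3C(=O)[C@@H]2[C@H]2C(=O)c3c(O)cc(O)cc3O[C@H]2c2ccc(OC)cc2)cc1
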